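C11–O aryl ether is cut first (Mitsunobu). C9–C11 is cut next (methylenation and hydroboration of a C9 ketone). C4–C5 and C1–C10 are cut last and together, which lifts ring A off ring B.
Enabling feature: C1–C4, with the C3 oxygen and the C4 gem-dimethyl group, map onto isopropyl vinyl ketone 1 in the form of its 2-silyloxydiene 2. Ring B (C5–C10: C6 carbonyl, C7=C8 bearing CH3, oxidisable C9, CH3-bearing C10) is 2,6-dimethyl-1,4-benzoquinone 3 in disguise.
Forward: ring B is bought intact, and a formal [4+2] (Mukaiyama–Michael, then Michael) closes ring A on it and creates both quaternary carbons C4 and C10. C5 is then inverted, C6 is parked as a silyl ether, C9 is homologated, the coumarin is attached, and C3 and C6 are brought to their final oxidation levels.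
Stereochemistry: a chiral boron Lewis acid sets C5 and, through the cis ring closure, C10. The C10 methyl group, helped by the axial C4 methyl group, then directs the kinetic protonation at C5, the hydroboration at C9 and the hydride attack at C3.
C3 stays masked as the TBS enol ether that the annulation delivers. This blocks retro-Michael unravelling to a hydroquinone and leaves only C6 and C9 to be told apart. The base-sensitive enone/aryloxymethyl array appears only in the last, neutral step.

Key step: step 2

Numbering: drimane numbering is used throughout (decalin C1–C10, C11 on C9, C12 on C8, methyl groups on C4 and C10). "11-Nordrimane" is the same skeleton without C11. Compounds 1, 3 and 13 are commercial.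
Assumption: the usual catalyst model does not give the sense of induction with confidence for this quinone and diene. The (S)-oxazaborolidine is written; if the first run gives the mirror-image adduct, the equally available (R)-oxazaborolidine replaces it and nothing else changes.

Step 1
Reactants: 1 4-methylpent-1-en-3-one
Product: 2 tert-butyldimethyl[(4-methylpenta-1,3-dien-3-yl)oxy]silane
Conditions: TBSOTf, Et3N, CH2Cl2, 0 °C
Reagents that add atoms: tert-butyldimethylsilyl triflate, CC(C)(C)[Si](C)(C)OS(=O)(=O)C(F)(F)F
Why: Soft enolisation: O-silylation by TBSOTf acidifies the only enolisable hydrogen of 1 (the isopropyl C–H) and Et3N removes it to give the cross-conjugated 2-silyloxydiene, for which no enol ether geometry arises because the new terminus carries two methyl groups.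

Step 2
Reactants: 2 tert-butyldimethyl[(4-methylpenta-1,3-dien-3-yl)oxy]silane; 3 2,6-dimethyl-1,4-benzoquinone
Product: 5 (5S,10R)-3-(tert-butyldimethylsilyloxy)-11-nordrima-2,7-diene-6,9-dione (cis-fused; the C3 TBS enol ether of cis-4,4,8,10-tetramethyloctal-7-ene-3,6,9-trione), via Mukaiyama–Michael zwitterion 4 (not isolated)
Conditions: (S)-3,3-diphenyl-1-(2-methylphenyl)tetrahydro-1H,3H-pyrrolo[1,2-c][1,3,2]oxazaborole (20 mol%), HN(SO2CF3)2 (18 mol%), CH2Cl2, −78 to −40 °C; Et3N quench
Reagents that add atoms: none
Why: Proposed new method: the N-protonated oxazaborolidine activates the quinone and the fully substituted silyl enol ether carbon C4 of 2 attacks the unsubstituted ring carbon C5 (Mukaiyama–Michael) to give zwitterion 4, whose boron-bound enolate carbon C10 then adds to the terminus C1 of the O-silylated vinyl ketone, so that C4–C5 and C1–C10 form in one flask, the silyl group stays on O3 and the outcome is that of a very asynchronous [4+2] cycloaddition. The closest known reactions are oxazaborolidinium-catalysed Diels–Alder additions of 2-silyloxybutadienes to methylated benzoquinones and achiral Lewis-acid double Michael reactions of hindered 2-silyloxydienes; untested is the union of a diene terminus carrying two methyl groups with an enantioselective catalyst. Ring A closes by a 6-endo-trig Michael addition, and because ring B of 4 is almost flat the C4–C1 chain can reach C10 only on the face on which it hangs from C5, which enforces the cis fusion. C5 is set by the catalyst, whose aryl group shields one face of the bound quinone and whose C–H···O contact singles out one of the two CH=C(CH3) units, and C10 follows from C5 through the cis closure, so the lasting stereocentre C10 is under catalyst control. The step needs regioselectivity and the substrates secure it: whichever carbonyl carries the boron, the reverse orientation would have to join C4 to methyl-bearing C10 and place two quaternary carbons side by side, whereas C5 bears only hydrogen and is the position at which this quinone accepts nucleophiles; the two C=C bonds of 3 are symmetry-equivalent and the trisubstituted C7=C8 left in 5 is too hindered for a second addition. Loss of H-5 from 4 would aromatise ring B, so the reaction is run cold and aprotic, where the intramolecular closure should outrun proton transfer.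

Step 3
Reactants: 5 (5S,10R)-3-(tert-butyldimethylsilyloxy)-11-nordrima-2,7-diene-6,9-dione (cis-fused)
Product: 7 (5R,10R)-3-(tert-butyldimethylsilyloxy)-11-nordrima-2,7-diene-6,9-dione (trans-fused; H-5 opposite to C10-CH3), via TMS dienol ether 6 (not isolated)
Conditions: TMSOTf, Et3N, CH2Cl2, 0 °C; crude 6, then Bu4NF (1.05 equiv), AcOH (3 equiv), THF, −78 °C; used without delay
Reagents that add atoms: none
Why: Soft enolisation of a cyclohexenone with a silyl triflate and Et3N normally goes to the α′ side, here H-5, and makes C5 planar, after which fluoride-triggered kinetic protonation of the released enolate by AcOH should place the hydrogen on the face of C5 turned away from the C10 methyl and the axial C4 methyl group and so give the trans fusion irreversibly, a course chosen because base equilibration cannot be trusted to favour trans while C6–C9 are all sp2 and the equatorial C4 methyl group is pressed against the C6 carbonyl; the TMS ether of the more stabilised enolate is cleaved ahead of the C3 TBS enol ether.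

Step 4
Reactants: 7 (5R,10R)-3-(tert-butyldimethylsilyloxy)-11-nordrima-2,7-diene-6,9-dione (trans-fused)
Product: 8 (5R,6S,10R)-3-(tert-butyldimethylsilyloxy)-6-hydroxy-11-nordrima-2,7-dien-9-one (6-OH axial and cis to C10-CH3)
Conditions: NaBH4, CeCl3·7H2O, MeOH–CH2Cl2, −78 °C
Reagents that add atoms: none
Why: Luche reduction: the cerium-modified borohydride adds 1,2 to C6, which is open on the face opposite the C10 methyl group, in preference to C9, which is wedged between quaternary C10 and methyl-bearing C8, and attack anti to the two axial methyl groups gives the axial (6S) alcohol, a stereocentre that is deleted again in step 11 and whose formation locks C5 against epimerisation.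

Step 5
Reactants: 8 (5R,6S,10R)-3-(tert-butyldimethylsilyloxy)-6-hydroxy-11-nordrima-2,7-dien-9-one
Product: 9 (5R,6S,10R)-3-(tert-butyldimethylsilyloxy)-6-(triethylsilyloxy)-11-nordrima-2,7-dien-9-one
Conditions: TESOTf, 2,6-lutidine, CH2Cl2, −78 to 0 °C
Reagents that add atoms: triethylsilyl triflate, CC[Si](CC)(CC)OS(=O)(=O)C(F)(F)F
Why: Silylation with a silyl triflate and 2,6-lutidine is forceful enough for an axial alcohol flanked by two syn-axial methyl groups, and TES is preferred to TBS because it is smaller going on and easier to remove from this pocket.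

Step 6
Reactants: 9 (5R,6S,10R)-3-(tert-butyldimethylsilyloxy)-6-(triethylsilyloxy)-11-nordrima-2,7-dien-9-one
Product: 10 (5S,6S,10R)-3-(tert-butyldimethylsilyloxy)-6-(triethylsilyloxy)drima-2,7,9(11)-triene
Conditions: Ph3PCH3Br (5 equiv), KOtBu (4.5 equiv), toluene, 90 °C
Reagents that add atoms: methyltriphenylphosphonium bromide, C[P+](c1ccccc1)(c1ccccc1)c1ccccc1.[Br-]
Why: Wittig methylenation: C9 is now the only carbonyl group and has no α-hydrogen, 2,6,6-trisubstituted cyclohexenones are known to accept Ph3P=CH2 at elevated temperature, the pseudo-equatorial H-6 is poorly aligned for γ-deprotonation, and keeping KOtBu below the phosphonium salt spares the silyl groups.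

Step 7
Reactants: 10 (5S,6S,10R)-3-(tert-butyldimethylsilyloxy)-6-(triethylsilyloxy)drima-2,7,9(11)-triene
Product: 12 (5S,6S,9R,10S)-3-(tert-butyldimethylsilyloxy)-6-(triethylsilyloxy)drima-2,7-dien-11-ol, via B-alkyl-9-BBN adduct 11 (not isolated)
Conditions: 9-BBN, THF, 0 to 40 °C; then 30% H2O2, 3 M NaOH, 0 °C
Reagents that add atoms: hydrogen peroxide, OO
Why: Hydroboration–oxidation: 9-BBN reacts far faster with the 1,1-disubstituted C9=C11 than with the two trisubstituted double bonds, places boron on C11 and delivers hydrogen to C9 from the face opposite the axial C10 methyl and the 6-OTES group, which sets C9 (R) with the CH2OH group equatorial and cis to the C10 methyl, and cold alkaline H2O2 replaces boron by oxygen with the enol ether intact.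

Step 8
Reactants: 12 (5S,6S,9R,10S)-3-(tert-butyldimethylsilyloxy)-6-(triethylsilyloxy)drima-2,7-dien-11-ol; 13 umbelliferone (7-hydroxycoumarin)
Product: 14 7-{[(5S,6S,9R,10S)-3-(tert-butyldimethylsilyloxy)-6-(triethylsilyloxy)drima-2,7-dien-11-yl]oxy}coumarin
Conditions: PPh3, DIAD (added last), THF, 0 °C to rt
Reagents that add atoms: none
Why: Mitsunobu etherification: the primary alcohol is activated as its oxyphosphonium salt and displaced by the acidic phenol 13 under neutral conditions, no stereocentre is involved, and adding DIAD last to excess PPh3 keeps the azo ester away from the enol ether.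

Step 9
Reactants: 14 7-{[(5S,6S,9R,10S)-3-(tert-butyldimethylsilyloxy)-6-(triethylsilyloxy)drima-2,7-dien-11-yl]oxy}coumarin
Product: 15 (5S,6S,9R,10S)-11-(coumarin-7-yloxy)-6-hydroxydrim-7-en-3-one
Conditions: HF·pyridine, pyridine, THF, 0 °C to rt
Reagents that add atoms: none
Why: Fluoride-mediated desilylation: buffered HF is small enough to reach the crowded C6 silyl ether, turns the C3 enol ether into the ketone by protonation at C2 (no stereocentre), and leaves the lactone and the allylic alcohol untouched.

Step 10
Reactants: 15 (5S,6S,9R,10S)-11-(coumarin-7-yloxy)-6-hydroxydrim-7-en-3-one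
Product: 16 (3R,5S,6S,9R,10S)-11-(coumarin-7-yloxy)drim-7-ene-3,6-diol
Conditions: NaBH4, MeOH–THF, −20 to 0 °C
Reagents that add atoms: none
Why: Borohydride reduction of the only ketone: axial hydride attack from the face opposite the C10 and axial C4 methyl groups, the normal course for 4,4-dimethyl-3-ketones in trans-decalins, gives the equatorial (3R) alcohol, and doing this while C6 is still an alcohol keeps alkoxide away from the later enone.

Step 11
Reactants: 16 (3R,5S,6S,9R,10S)-11-(coumarin-7-yloxy)drim-7-ene-3,6-diol
Product: 17 ligupersin A
Conditions: activated MnO2 (excess), CH2Cl2, rt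
Reagents that add atoms: none
Why: MnO2 oxidation is selective for the allylic C6 alcohol over the saturated neopentyl C3 alcohol, and its neutral heterogeneous conditions avoid both epimerisation at C5 and vinylogous β-elimination of the aryloxide through deprotonation at C9.

Compound list
1 | 4-methylpent-1-en-3-one | CC(C)C(=O)C=C | starting material
2 | tert-butyldimethyl[(4-methylpenta-1,3-dien-3-yl)oxy]silane | CC(C)=C(O[Si](C)(C)C(C)(C)C)C=C | intermediate
3 | 2,6-dimethyl-1,4-benzoquinone | CC1=CC(=O)C=C(C)C1=O | starting material
4 | Mukaiyama–Michael zwitterion: C5-alkylated quinone enolate (C9–O−, C9=C10) carrying the O-silylated vinyl ketone chain C4–C1, drawn without the boron catalyst | CC1=CC(=O)[C@@H](C(C)(C)C(C=C)=[O+][Si](C)(C)C(C)(C)C)C(C)=C1[O-] | intermediate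
5 | (5S,10R)-3-(tert-butyldimethylsilyloxy)-11-nordrima-2,7-diene-6,9-dione, cis-fused | CC1=CC(=O)[C@H]2C(C)(C)C(O[Si](C)(C)C(C)(C)C)=CC[C@@]2(C)C1=O | intermediate
6 | (10R)-3-(tert-butyldimethylsilyloxy)-6-(trimethylsilyloxy)-11-nordrima-2,5,7-trien-9-one | CC1=CC(O[Si](C)(C)C)=C2C(C)(C)C(O[Si](C)(C)C(C)(C)C)=CC[C@@]2(C)C1=O | intermediate
7 | (5R,10R)-3-(tert-butyldimethylsilyloxy)-11-nordrima-2,7-diene-6,9-dione, trans-fused | CC1=CC(=O)[C@@H]2C(C)(C)C(O[Si](C)(C)C(C)(C)C)=CC[C@@]2(C)C1=O | intermediate
8 | (5R,6S,10R)-3-(tert-butyldimethylsilyloxy)-6-hydroxy-11-nordrima-2,7-dien-9-one | CC1=C[C@H](O)[C@@H]2C(C)(C)C(O[Si](C)(C)C(C)(C)C)=CC[C@@]2(C)C1=O | intermediate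
9 | (5R,6S,10R)-3-(tert-butyldimethylsilyloxy)-6-(triethylsilyloxy)-11-nordrima-2,7-dien-9-one | CC1=C[C@H](O[Si](CC)(CC)CC)[C@@H]2C(C)(C)C(O[Si](C)(C)C(C)(C)C)=CC[C@@]2(C)C1=O | intermediate
10 | (5S,6S,10R)-3-(tert-butyldimethylsilyloxy)-6-(triethylsilyloxy)drima-2,7,9(11)-triene | CC1=C[C@H](O[Si](CC)(CC)CC)[C@@H]2C(C)(C)C(O[Si](C)(C)C(C)(C)C)=CC[C@@]2(C)C1=C | intermediate
11 | 9-[3-(tert-butyldimethylsilyloxy)-6-(triethylsilyloxy)drima-2,7-dien-11-yl]-9-borabicyclo[3.3.1]nonane, configuration as in 12 | CC1=C[C@H](O[Si](CC)(CC)CC)[C@@H]2C(C)(C)C(O[Si](C)(C)C(C)(C)C)=CC[C@@]2(C)[C@@H]1CB1C2CCCC1CCC2 | intermediate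
12 | (5S,6S,9R,10S)-3-(tert-butyldimethylsilyloxy)-6-(triethylsilyloxy)drima-2,7-dien-11-ol | CC1=C[C@H](O[Si](CC)(CC)CC)[C@@H]2C(C)(C)C(O[Si](C)(C)C(C)(C)C)=CC[C@@]2(C)[C@@H]1CO | intermediate
13 | umbelliferone (7-hydroxycoumarin) | O=c1ccc2ccc(O)cc2o1 | starting material
14 | 7-{[(5S,6S,9R,10S)-3-(tert-butyldimethylsilyloxy)-6-(triethylsilyloxy)drima-2,7-dien-11-yl]oxy}coumarin | CC1=C[C@H](O[Si](CC)(CC)CC)[C@@H]2C(C)(C)C(O[Si](C)(C)C(C)(C)C)=CC[C@@]2(C)[C@@H]1COc1ccc2ccc(=O)oc2c1 | intermediate
15 | (5S,6S,9R,10S)-11-(coumarin-7-yloxy)-6-hydroxydrim-7-en-3-one | CC1=C[C@H](O)[C@@H]2C(C)(C)C(=O)CC[C@@]2(C)[C@@H]1COc1ccc2ccc(=O)oc2c1 | intermediate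
16 | (3R,5S,6S,9R,10S)-11-(coumarin-7-yloxy)drim-7-ene-3,6-diol | CC1=C[C@H](O)[C@@H]2C(C)(C)[C@H](O)CC[C@@]2(C)[C@@H]1COc1ccc2ccc(=O)oc2c1 | intermediate
17 | ligupersin A, (3R,5S,9R,10S)-11-(coumarin-7-yloxy)-3-hydroxydrim-7-en-6-one | CC1=CC(=O)[C@@H]2C(C)(C)[C@H](O)CC[C@@]2(C)[C@@H]1COc1ccc2ccc(=O)oc2c1 | target

Total step count: 11. Longest linear sequence: 11 steps (1 to 17).

Steps most likely to fail

1. Step 2.
- What may go wrong: the s-cis form of 2 is penalised by the methyl group cis to the vinyl unit. The boron catalyst is expected to prefer the less crowded C6 carbonyl, which polarises C10 rather than C5. After the first C–C bond the intermediate can lose H-5 and aromatise. Each of these processes would cost conversion or facial selectivity.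
- Fallback, setting out from 2 and 3: the cycloaddition is run without any Lewis acid under high pressure (CH2Cl2, about 12 kbar, rt). Under these conditions the free quinone is polarised by its C9 carbonyl toward attack at C5, and no acid is present to promote aromatisation. This gives the racemic cis adduct F1. Preparative chromatography on a chiral stationary phase (amylose tris(3,5-dimethylphenylcarbamate)) separates it into 5 and its mirror image F2. The route is rejoined at 5.

2. Step 3.
- What may go wrong: enolisation may go toward the C8 methyl group instead of the crowded H-5. The C3 enol ether may be lost to fluoride. Protonation may be less face-selective than the two axial methyl groups suggest.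
- Fallback, setting out from 5: the irreversible ketonisation is replaced by reversible enolisation. DBU in toluene (or basic alumina) sets up the cis/trans equilibrium through the C6 ketone, under which enolisation toward C12 is harmless because it reverts. Compound 7 is removed by chromatography and recovered 5 is resubmitted. No new compound is made (F0). The route is rejoined at 7.

3. Step 6.
- What may go wrong: the ylide may fail to add to a carbonyl group wedged between C10 and C8 and screened on one face by the C10 methyl and the 6-OTES group. It may then act only as a base, and residual alkoxide may strip the enol ether at 90 °C.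
- Fallback, setting out from 9: MeLi/CeCl3 (THF, −78 °C) adds the smallest carbon nucleophile to C9 from the face opposite the C10 methyl group. This gives the tertiary allylic alcohol F3, whose only β-hydrogens are those of the new methyl group. Syn-elimination with methyl N-(triethylammoniosulfonyl)carbamate (Burgess reagent, toluene, 50 °C) can therefore only form the exocyclic C9=C11 bond. The route is rejoined at 10.

Further compounds
F1 | step 2 | racemic cis-3-(tert-butyldimethylsilyloxy)-11-nordrima-2,7-diene-6,9-dione (5 and its mirror image) | CC1=CC(=O)[C@H]2C(C)(C)C(O[Si](C)(C)C(C)(C)C)=CC[C@@]2(C)C1=O.CC1=CC(=O)[C@@H]2C(C)(C)C(O[Si](C)(C)C(C)(C)C)=CC[C@]2(C)C1=O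
F2 | step 2 | (5R,10S)-3-(tert-butyldimethylsilyloxy)-11-nordrima-2,7-diene-6,9-dione, mirror image of 5 | CC1=CC(=O)[C@@H]2C(C)(C)C(O[Si](C)(C)C(C)(C)C)=CC[C@]2(C)C1=O
F0 | step 3 | none | none
F3 | step 6 | 3-(tert-butyldimethylsilyloxy)-6-(triethylsilyloxy)drima-2,7-dien-9-ol, 9-OH cis to C10-CH3, other centres as in 9 | CC1=C[C@H](O[Si](CC)(CC)CC)[C@@H]2C(C)(C)C(O[Si](C)(C)C(C)(C)C)=CC[C@@]2(C)[C@]1(C)O
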